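**Retrosynthetic overview**

1. Ilicicolin J (23) comes from global O-dealkylation of 21, and 21 from Suzuki–Miyaura coupling of dienyl triflate 19 with (E)-prop-1-enylboronic acid. The propenyl-bearing ring A carbon C1 is therefore carried as a ketone/enol until late.
2. Ring A (C1, C2, C3, C4, C4a, C8a) is closed by a formal [4+2] annulation of β-diketone 14 with propanal. Propanal supplies C3 and C4 (with its methyl group), and the bonds C2–C3 and C4–C4a form in one operation by Knoevenagel condensation and 6π-electrocyclisation.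
3. Enabling feature: C2 of ring A lies between the exocyclic aroyl C=O and ring carbon C1 (a latent ketone), so it is a 1,3-dicarbonyl methylene. C1=O is conjugated with the ring B alkene C8a=C4a, so C4a is the electrophilic end of a 3-oxy-hexatriene C4=C3–C2=C1–C8a=C4a.
4. Diketone 14 comes from C-acylation of (S)-1-acetyl-5-methylcyclohexene 12 with nicotinoyl chloride 13. Ketone 12 is made from (S)-citronellyl bromide (Grignard acylation, ozonolysis, aldol cyclisation); 13 from 5-bromo-2,4-dimethoxypyridine (Suzuki coupling, directed lithiation/carboxylation).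
5. Ring order: pyridine ring bought, ring B by aldol condensation, ring A in the key step, pyridone unmasked last.

Key step: step 7

Remark: the 1,3-dicarbonyl compounds 14 and 18 are drawn as single tautomers (14 as the diketone, 18 as the ring enol); both are expected to be chelated enols in solution.

Ring A is the cyclohexadiene ring and ring B the methylcyclohexane ring; locants are those of the hexahydronaphthalene in 23.

**Route**

Step 1
Reactants: 1 5-bromo-2,4-dimethoxypyridine; 2 [4-(methoxymethoxy)phenyl]boronic acid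
Product: 3 2,4-dimethoxy-5-[4-(methoxymethoxy)phenyl]pyridine
Conditions: Pd(PPh3)4 (5 mol%), K2CO3, 1,4-dioxane/H2O, 90 °C
Reagents that add atoms: none
Why: Suzuki–Miyaura cross-coupling of a bromopyridine with an arylboronic acid is routine, and the methyl and methoxymethyl (MOM) ethers are inert to the basic conditions.

Step 2
Reactants: 3 2,4-dimethoxy-5-[4-(methoxymethoxy)phenyl]pyridine
Product: 5 2,4-dimethoxy-5-[4-(methoxymethoxy)phenyl]pyridine-3-carboxylic acid, via aryllithium 4 (not isolated)
Conditions: n-BuLi, THF, −78 → −40 °C; CO2 (gas), −78 °C → rt; aq. HCl work-up to pH 4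
Reagents that add atoms: carbon dioxide, O=C=O
Why: Directed ortho-metalation should occur at C3, the position flanked by both methoxy groups and the most acidic C–H, and carboxylation of the aryllithium gives the acid; no stereocenter is involved.

Step 3
Reactants: 6 (S)-citronellyl bromide [(6S)-8-bromo-2,6-dimethyloct-2-ene]; 7 N-methoxy-N-methylacetamide
Product: 9 (5S)-5,9-dimethyldec-8-en-2-one, via Grignard reagent 8 (not isolated)
Conditions: Mg, THF, 40 °C; then 7, 0 °C → rt; aq. NH4Cl
Reagents that add atoms: none
Why: Grignard formation from the primary bromide and acylation by the N-methoxy-N-methyl amide should stop at the ketone through the chelated tetrahedral intermediate; the remote methyl-bearing stereocenter is untouched.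

Step 4
Reactants: 9 (5S)-5,9-dimethyldec-8-en-2-one
Product: 11 (4S)-4-methyl-7-oxooctanal, via ozonide 10 (not isolated)
Conditions: O3, CH2Cl2, −78 °C; then PPh3, −78 °C → rt
Reagents that add atoms: ozone, [O-][O+]=O
Why: Ozonolysis with reductive work-up cleaves the only alkene to the aldehyde and acetone; the ketone and the stereocenter are not affected.

Step 5
Reactants: 11 (4S)-4-methyl-7-oxooctanal
Product: 12 1-[(5S)-5-methylcyclohex-1-en-1-yl]ethan-1-one
Conditions: KOH (2% aq.), MeOH, 0 °C → rt
Reagents that add atoms: none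
Why: Intramolecular aldol condensation under hydroxide should close ring B by attack of the ketone CH2 enolate on the more electrophilic aldehyde (six-membered ring), and E1cB dehydration gives the conjugated 1-acylcyclohexene; the methyl-bearing center is γ to both carbonyl groups and cannot epimerise.

Step 6
Reactants: 5 2,4-dimethoxy-5-[4-(methoxymethoxy)phenyl]pyridine-3-carboxylic acid; 12 1-[(5S)-5-methylcyclohex-1-en-1-yl]ethan-1-one
Product: 14 1-{2,4-dimethoxy-5-[4-(methoxymethoxy)phenyl]pyridin-3-yl}-3-[(5S)-5-methylcyclohex-1-en-1-yl]propane-1,3-dione, via acid chloride 13 (not isolated)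
Conditions: 5, 1-chloro-N,N,2-trimethylprop-1-en-1-amine, CH2Cl2, 0 °C → rt; separately 12, LiN(SiMe3)2 (2.2 equiv), THF, −78 °C; add the solution of 13, −78 → 0 °C; aq. NH4Cl
Reagents that add atoms: none
Why: Crossed Claisen-type C-acylation of the kinetic methyl-side lithium enolate of the enone with an acid chloride made under neutral conditions (which spares the MOM ether) should give the 1,3-diketone, the extra amide base keeping the more acidic product deprotonated; no stereocenter is formed.

Step 7
Reactants: 14 1-{2,4-dimethoxy-5-[4-(methoxymethoxy)phenyl]pyridin-3-yl}-3-[(5S)-5-methylcyclohex-1-en-1-yl]propane-1,3-dione; 15 propanal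
Product: 18 {2,4-dimethoxy-5-[4-(methoxymethoxy)phenyl]pyridin-3-yl}[(4aS,7S,8aS)-1-hydroxy-4,7-dimethyl-4a,5,6,7,8,8a-hexahydronaphthalen-2-yl]methanone, via Knoevenagel adduct 16 (not isolated), via enedione 17 (not isolated)
Conditions: propanal (3 equiv), piperidine (20 mol%), AcOH (20 mol%), 4 Å molecular sieves, toluene, rt, then 70 °C
Reagents that add atoms: none
Why: Proposed new method: piperidinium acetate should condense propanal with the 1,3-diketone methylene C2 of 14 (Knoevenagel, C2–C3 bond) to give 16, whose dienol(ate) is a 3-oxy-hexatriene C4=C3–C2=C1(O)–C8a=C4a that closes by 6π-disrotatory electrocyclisation, equivalent to an intramolecular vinylogous Michael addition of C4 to the cyclohexenyl ketone (C4–C4a bond), and proton shifts via 17 should end in the chelated dienol 18. The closest known reaction types are the Knoevenagel/6π-electrocyclisation cascades of 1,3-dicarbonyl compounds with aldehydes, the anion-accelerated electrocyclisation of oxido-hexatrienes and the enamine-mediated Robinson annulation of aldehydes with 1-acylcyclohexenes; a cyclohexenyl β-diketone has not been combined with an enolisable aliphatic aldehyde in this way. Ring A is closed at C4–C4a in a 6π (6-endo-trig) mode onto the ring B alkene, the C2–C3 bond having been made just before in the intermolecular condensation. C4a is set in the ring closure: the new C4–C4a bond has to be equatorial on ring B to become part of the fused cyclohexadiene, so the chair-like transition state with the C7 methyl group equatorial should give the 4a,7-trans relationship; C8a, α to C1=O and epimerisable, should settle in the trans-fused all-equatorial arrangement, and the C4 center of 17 is erased on enolisation. The step needs C- over O-cyclisation and 1:1 coupling instead of Michael bis-adducts: oxa-Michael closure of the enol oxygen onto C4a is reversible whereas the carbocycle is drained into the stable dienol 18, and excess volatile propanal with a low amine loading should keep 16 from accumulating.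

Step 8
Reactants: 18 {2,4-dimethoxy-5-[4-(methoxymethoxy)phenyl]pyridin-3-yl}[(4aS,7S,8aS)-1-hydroxy-4,7-dimethyl-4a,5,6,7,8,8a-hexahydronaphthalen-2-yl]methanone
Product: 19 (4aS,7S,8aS)-2-{2,4-dimethoxy-5-[4-(methoxymethoxy)phenyl]pyridine-3-carbonyl}-4,7-dimethyl-4a,5,6,7,8,8a-hexahydronaphthalen-1-yl trifluoromethanesulfonate
Conditions: NaH, THF, 0 °C; PhNTf2, 0 °C → rt; aq. NH4Cl
Reagents that add atoms: N-phenylbis(trifluoromethanesulfonimide), O=S(=O)(N(c1ccccc1)S(=O)(=O)C(F)(F)F)C(F)(F)F
Why: Enol triflate formation from the sodium enolate of a β-diketone; O-sulfonylation is expected at the ring oxygen on C1, which keeps the C1=C2–C3=C4 diene, because the aroyl oxygen is shielded by the two flanking methoxy groups of the twisted pyridine; no stereocenter is formed.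

Step 9
Reactants: 19 the C1 dienyl triflate; 20 (E)-prop-1-en-1-ylboronic acid
Product: 21 {2,4-dimethoxy-5-[4-(methoxymethoxy)phenyl]pyridin-3-yl}{(4aS,7S,8aS)-4,7-dimethyl-1-[(1E)-prop-1-en-1-yl]-4a,5,6,7,8,8a-hexahydronaphthalen-2-yl}methanone
Conditions: Pd(PPh3)4 (5 mol%), K3PO4, 1,4-dioxane/H2O (10:1), 50 °C
Reagents that add atoms: none
Why: Suzuki–Miyaura coupling of a β-acyl vinyl triflate with an alkenylboronic acid should proceed with retention of the (E)-geometry and of the triflate position; C8a, now γ to the ketone, stays in the favoured trans-fused configuration under the mild base.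

Step 10
Reactants: 21 the tri-O-protected ilicicolin J
Product: 23 ilicicolin J, 3-{(4aS,7S,8aS)-4,7-dimethyl-1-[(1E)-prop-1-en-1-yl]-4a,5,6,7,8,8a-hexahydronaphthalene-2-carbonyl}-4-hydroxy-5-(4-hydroxyphenyl)pyridin-2(1H)-one, via tris(trimethylsilyl) ether 22 (not isolated)
Conditions: Me3SiCl, NaI, MeCN, 0 °C → rt; then aq. NaHCO3/Na2S2O3
Reagents that add atoms: none
Why: Iodotrimethylsilane made in the flask should cleave the MOM ether and both pyridyl methyl ethers (an imidate and a vinylogous ester, both activated by the 3-acyl group) by SN2 dealkylation, and hydrolytic work-up releases the 4-hydroxy-2-pyridone and the phenol; no stereocenter is touched.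

**Compound list**

1 | 5-bromo-2,4-dimethoxypyridine | COc1cc(OC)c(Br)cn1 | starting material
2 | [4-(methoxymethoxy)phenyl]boronic acid | COCOc1ccc(B(O)O)cc1 | starting material
3 | 2,4-dimethoxy-5-[4-(methoxymethoxy)phenyl]pyridine | COCOc1ccc(-c2cnc(OC)cc2OC)cc1 | intermediate
4 | {2,4-dimethoxy-5-[4-(methoxymethoxy)phenyl]pyridin-3-yl}lithium | COCOc1ccc(-c2cnc(OC)c([Li])c2OC)cc1 | intermediate
5 | 2,4-dimethoxy-5-[4-(methoxymethoxy)phenyl]pyridine-3-carboxylic acid | COCOc1ccc(-c2cnc(OC)c(C(=O)O)c2OC)cc1 | intermediate
6 | (S)-citronellyl bromide, (6S)-8-bromo-2,6-dimethyloct-2-ene | C[C@@H](CCC=C(C)C)CCBr | starting material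
7 | N-methoxy-N-methylacetamide | CC(=O)N(C)OC | starting material
8 | [(3S)-3,7-dimethyloct-6-en-1-yl]magnesium bromide | C[C@@H](CCC=C(C)C)CC[Mg]Br | intermediate
9 | (5S)-5,9-dimethyldec-8-en-2-one | C[C@@H](CCC=C(C)C)CCC(C)=O | intermediate
10 | (5S)-7-(5,5-dimethyl-1,2,4-trioxolan-3-yl)-5-methylheptan-2-one (ozonide, epimers at the ring carbon) | C[C@@H](CCC1OOC(C)(C)O1)CCC(C)=O | intermediate
11 | (4S)-4-methyl-7-oxooctanal | C[C@@H](CCC=O)CCC(C)=O | intermediate
12 | 1-[(5S)-5-methylcyclohex-1-en-1-yl]ethan-1-one | CC(=O)C1=CCC[C@H](C)C1 | intermediate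
13 | 2,4-dimethoxy-5-[4-(methoxymethoxy)phenyl]pyridine-3-carbonyl chloride | COCOc1ccc(-c2cnc(OC)c(C(Cl)=O)c2OC)cc1 | intermediate
14 | 1-{2,4-dimethoxy-5-[4-(methoxymethoxy)phenyl]pyridin-3-yl}-3-[(5S)-5-methylcyclohex-1-en-1-yl]propane-1,3-dione | COCOc1ccc(-c2cnc(OC)c(C(=O)CC(=O)C3=CCC[C@H](C)C3)c2OC)cc1 | intermediate
15 | propanal | CCC=O | starting material
16 | 2-propylidene derivative of 14 (Knoevenagel adduct, E/Z mixture) | CCC=C(C(=O)c1c(OC)ncc(-c2ccc(OCOC)cc2)c1OC)C(=O)C1=CCC[C@H](C)C1 | intermediate
17 | (4aR,7S,8aS)-2-{2,4-dimethoxy-5-[4-(methoxymethoxy)phenyl]pyridine-3-carbonyl}-4,7-dimethyl-4a,5,6,7,8,8a-hexahydronaphthalen-1(4H)-one (same spatial arrangement at C4a, C7, C8a as 18; epimers at C4) | O=C1C(C(=O)c2c(OC)ncc(-c3ccc(OCOC)cc3)c2OC)=CC(C)[C@H]2CC[C@H](C)C[C@H]12 | intermediate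
18 | {2,4-dimethoxy-5-[4-(methoxymethoxy)phenyl]pyridin-3-yl}[(4aS,7S,8aS)-1-hydroxy-4,7-dimethyl-4a,5,6,7,8,8a-hexahydronaphthalen-2-yl]methanone (trans-fused, 7-methyl equatorial) | OC1=C(C(=O)c2c(OC)ncc(-c3ccc(OCOC)cc3)c2OC)C=C(C)[C@H]2CC[C@H](C)C[C@H]12 | intermediate
19 | (4aS,7S,8aS)-2-{2,4-dimethoxy-5-[4-(methoxymethoxy)phenyl]pyridine-3-carbonyl}-4,7-dimethyl-4a,5,6,7,8,8a-hexahydronaphthalen-1-yl trifluoromethanesulfonate | O=S(=O)(OC1=C(C(=O)c2c(OC)ncc(-c3ccc(OCOC)cc3)c2OC)C=C(C)[C@H]2CC[C@H](C)C[C@H]12)C(F)(F)F | intermediate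
20 | (E)-prop-1-en-1-ylboronic acid | C/C=C/B(O)O | starting material
21 | {2,4-dimethoxy-5-[4-(methoxymethoxy)phenyl]pyridin-3-yl}{(4aS,7S,8aS)-4,7-dimethyl-1-[(1E)-prop-1-en-1-yl]-4a,5,6,7,8,8a-hexahydronaphthalen-2-yl}methanone | C/C=C/C1=C(C(=O)c2c(OC)ncc(-c3ccc(OCOC)cc3)c2OC)C=C(C)[C@H]2CC[C@H](C)C[C@H]12 | intermediate
22 | tris(trimethylsilyl) ether of 23 (pyridine 2-O, 4-O and phenol O silylated) | C/C=C/C1=C(C(=O)c2c(O[Si](C)(C)C)ncc(-c3ccc(O[Si](C)(C)C)cc3)c2O[Si](C)(C)C)C=C(C)[C@H]2CC[C@H](C)C[C@H]12 | intermediate
23 | ilicicolin J, 3-{(4aS,7S,8aS)-4,7-dimethyl-1-[(1E)-prop-1-en-1-yl]-4a,5,6,7,8,8a-hexahydronaphthalene-2-carbonyl}-4-hydroxy-5-(4-hydroxyphenyl)pyridin-2(1H)-one | C/C=C/C1=C(C(=O)c2c(O)c(-c3ccc(O)cc3)c[nH]c2=O)C=C(C)[C@H]2CC[C@H](C)C[C@H]12 | target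

**Step count and risks**

Total step count: 10.
Longest linear sequence: 8 steps (steps 3, 4, 5, 6, 7, 8, 9, 10, from 6).

Steps most likely to fail:

1. Step 7 (proposed new method). The Knoevenagel adduct may be consumed by Michael addition of a second diketone or by oxygen cyclisation faster than the carbocyclisation, and facial selection at C4a may be incomplete. The fallback closes ring A stepwise with known reactions, sets out from 14 and comes back at 18. C-alkylation of 14 with 2,3-dibromopropene (K2CO3, acetone) should give the 2-(2-bromoprop-2-en-1-yl) diketone F1. Bu3SnH and AIBN in benzene at 80 °C under slow addition should generate the vinyl radical at C4, which adds to the enone carbon C4a in the 6-endo mode to give the 4-methylidene diketone F2; the same equatorial ring-fusion preference applies. RhCl3·3H2O in ethanol at 70 °C should then move the exocyclic double bond into ring A to give dienol 18.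

2. Step 8. Sulfonylation may occur at the aroyl oxygen instead of the ring oxygen, that is, loss of regiocontrol between the two enolate oxygens. The fallback sets out from 18 and comes back at 21. It replaces kinetic O-sulfonylation by a reversible, sterically governed enol ether formation: HC(OMe)3, MeOH and pyridinium p-toluenesulfonate at rt should give the C1 methyl enol ether F3, because methanol cannot add to the hindered aroyl carbon. Addition–elimination of lithium di[(E)-prop-1-enyl]cuprate, made from (E)-1-bromopropene, t-BuLi and CuI in Et2O at −78 °C, on this vinylogous ester should then deliver 21 directly.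

3. Step 10. Iodide or acid may add to the cross-conjugated trienone, double bonds may isomerise during the dealkylation, and cleavage of the 2-methoxy group may stay incomplete. The fallback sets out from 21 and comes back at 23; it unmasks in two mechanistically different stages through an isolable intermediate. BCl3 in CH2Cl2 at −78 °C should remove, by chelation to the ketone, only the 4-methoxy group and the MOM ether and give the 4-hydroxy-2-methoxypyridine phenol F4. The remaining 2-methoxy group, now an acyl-activated imidate, would then be hydrolysed with dilute aqueous HCl in THF at 40 °C to give 23.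

**Further compounds**

F1 | step 7 | 2-(2-bromoprop-2-en-1-yl)-1-{2,4-dimethoxy-5-[4-(methoxymethoxy)phenyl]pyridin-3-yl}-3-[(5S)-5-methylcyclohex-1-en-1-yl]propane-1,3-dione | C=C(Br)CC(C(=O)c1c(OC)ncc(-c2ccc(OCOC)cc2)c1OC)C(=O)C1=CCC[C@H](C)C1
F2 | step 7 | (4aS,7S,8aS)-2-{2,4-dimethoxy-5-[4-(methoxymethoxy)phenyl]pyridine-3-carbonyl}-7-methyl-4-methylideneoctahydronaphthalen-1(2H)-one (epimers at C2) | O=C1C(C(=O)c2c(OC)ncc(-c3ccc(OCOC)cc3)c2OC)CC(=C)[C@H]2CC[C@H](C)C[C@H]12
F3 | step 8 | {2,4-dimethoxy-5-[4-(methoxymethoxy)phenyl]pyridin-3-yl}[(4aS,7S,8aS)-1-methoxy-4,7-dimethyl-4a,5,6,7,8,8a-hexahydronaphthalen-2-yl]methanone | COC1=C(C(=O)c2c(OC)ncc(-c3ccc(OCOC)cc3)c2OC)C=C(C)[C@H]2CC[C@H](C)C[C@H]12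
F4 | step 10 | [4-hydroxy-5-(4-hydroxyphenyl)-2-methoxypyridin-3-yl]{(4aS,7S,8aS)-4,7-dimethyl-1-[(1E)-prop-1-en-1-yl]-4a,5,6,7,8,8a-hexahydronaphthalen-2-yl}methanone | C/C=C/C1=C(C(=O)c2c(OC)ncc(-c3ccc(O)cc3)c2O)C=C(C)[C@H]2CC[C@H](C)C[C@H]12
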